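Readings and results are simulated for an exercise; noise was put on by code.

Read the runs before you reckon anything.

the same everywhere: free monomer 0.38 M; initiator 0.76 mM

| flask | protic impurity | remark | time |
|---|---|---|---|
| noon | 0.0095 M | run made earlier |  |
| dawn | 0.038 M | run made earlier |  |
| flask | 0.0190 M |  | 20 h |

| run | time / h | monomer in chains / % | free monomer / % |
|---|---|---|---|
| noon | 0.833 | 3.0 | 94.6 |
| noon | 2.50 | 10.6 | 87.3 |
| noon | 5.00 | 21.6 | 76.1 |
| noon | 6.00 | 26.0 | 71.7 |
| noon | 10.0 | 38.6 | 58.6 |
| noon | 12.0 | 44.6 | 52.4 |
| noon | 15.0 | 53.0 | 44.6 |
| dawn | 1.33 | 5.1 | 85.6 |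
| dawn | 2.00 | 6.9 | 82.9 |
| dawn | 3.00 | 10.8 | 77.8 |
| dawn | 5.00 | 19.8 | 71.7 |
| dawn | 6.00 | 23.0 | 67.8 |
| dawn | 10.0 | 35.9 | 55.0 |
| dawn | 15.0 | 47.2 | 43.0 |

(readings scatter by 0.5 percentage points)

- the average divides the monomer in chains by the number of chains begun, living and dead together
- steps that have been proposed: free monomer + living end -> monomer in chains + living end; initiator -> spent initiator; free monomer + initiator -> living end + monomer in chains; protic impurity + free monomer -> quenched substrate
- the earlier runs do not show the number of chains; that part of a forecast is a guess

* average number of monomer units in a chain (chains begun, living or dead) at 20 h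
* part of the free monomer that has reacted at 20 h

What does the protic impurity do? At the last readings, free monomer and monomer in chains fall short of the charge by 2.40% in the noon run and 9.80% in the dawn run. Those impurity charges are 2.50% and 10.0% of the free monomer. So I read one monomer lost per impurity, and this flask should lose 5.00%.

What consumes the rest? Free monomer falls nearly straight in its logarithm. Between the third and last readings, the noon run gives 0.0534 h⁻¹. Between its fourth and last readings, the dawn run gives 0.0511 h⁻¹. Their mean is 0.0523 h⁻¹. Call it the monomer clock: the fractional loss of free monomer per hour, a pseudo-first-order constant read at one initiator charge.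

Why should it follow the initiator? On the proposed steps, initiator divides between two routes, each first order in initiator. With the free monomer and protic impurity charges held, living ends and the clock should go with the initiator charge.

And this flask? My reckoning leaves 33.4% free monomer at 20 h, so 66.6% has reacted.

And the chain length? The clock does not count chains, so I commit to no figure.

The forecast gives 66% reacted, a little below mine, and a chain length of 800, “which is very uncertain”.

The simulation gives 66.3% reacted and a chain length of 3180.

    free monomer + living end → monomer in chains + living end, rate k1*[living end]*[free monomer] (k = 12.0 M⁻¹ min⁻¹)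
    initiator → spent initiator (k = 0.0410 min⁻¹)
    free monomer + initiator → living end + monomer in chains (k = 0.0120 M⁻¹ min⁻¹)
    protic impurity + free monomer → quenched substrate (k = 0.200 M⁻¹ min⁻¹)

This flask holds 33.7% free monomer at 20.0 h, against the clock's 33.4%. Its living ends stand at 7.33 × 10⁻⁵ M, and the forecast's chain length is a quarter of the simulated one. A neighbouring flask is charged with 3.0 × 10⁻⁴ M initiator, other charges unchanged. Its clock becomes 0.0206 h⁻¹, which leaves 62.9% free monomer at 20 h. That neighbouring flask holds 63.0% free monomer, 2.91 × 10⁻⁵ M living ends and 32.0% monomer in chains, with a chain length of 4190.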